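**Plan**

- Retrosynthesis: take off the four O-allyl groups; turn the C7 prenyl group back into C7–CHO (two Wittig steps); cut ring B at C5–C6 (Michael) and then at C1–C8 ([3,3]), which removes the whole C6–C7–C8 bridge and flattens the bicyclo[3.3.1]nonane to aryl allyl ether 16; cut the ether C–O to acylphloroglucinol 10 and allylic alcohol 15.
- Enabling feature: ring A (C1–C2–C3–C4–C5–C9) is a dearomatised acylphloroglucinol in which C1 and C5 are the two prenylated carbons ortho to the oxygen on C9. A 2-formylallyl unit hung on that oxygen can pass C8 to C1 by a [3,3] shift and then offer C6, now part of a 2-methylene aldehyde, to the enolate carbon C5.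
- Forward: the aroyl ring and phloroglucinol are joined and C-prenylated (10); a syn-carbometalation gives the tetrasubstituted alkene 15; ether 16; one operation makes C1–C8 and closes ring B through C5–C6; then the C7 side chain and deprotection. Ring A is the former aromatic ring; ring B arises in step 10.
- Stereochemistry: the (E)-geometry of 15 and the chair [3,3] transition state fix C8 relative to C1; a chiral ammonium counter-cation chooses between the two enantiotopic faces of an ortho carbon (absolute sense at C1); C5 follows geometrically; C7 is set by equilibration to the equatorial aldehyde.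

Key step: step 10

Assumption: the target is treated as the C4-enol tautomer drawn; atoms are numbered C1–C9 as in the bicyclo[3.3.1]nonane core (C1, C5 bridgeheads, C9 bridging carbonyl, C8 the methyl/homoprenyl carbon). The sense of induction of the chiral cation in step 10 cannot be predicted, so the cinchonidine-derived salt is written and its cinchonine-derived pseudo-enantiomer would be taken if the sense is opposite.

Step 1
Reactants: 1 2,4,5-trihydroxybenzaldehyde
Product: 2 2,4,5-tris(allyloxy)benzaldehyde
Conditions: allyl bromide (3.6 equiv), K2CO3, DMF, 60 °C, Ar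
Reagents that add atoms: allyl bromide, C=CCBr
Why: Williamson etherification (SN2) of all three phenols; the allyl ethers tolerate the bases, organometallics and dilute acid used later and leave together in step 14.

Step 2
Reactants: 3 phloroglucinol
Product: 4 1,3,5-tris(methoxymethoxy)benzene
Conditions: MOMCl (3.6 equiv), i-Pr2NEt, DMF, 0 °C → rt
Reagents that add atoms: chloromethyl methyl ether, COCCl
Why: O-alkylation of the phenols by the chloromethyl ether gives the tris-MOM ether, whose acetal oxygens direct the lithiation of step 3 and which is cleaved by acid without touching allyl ethers.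

Step 3
Reactants: 4 1,3,5-tris(methoxymethoxy)benzene; 2 2,4,5-tris(allyloxy)benzaldehyde
Product: 6 [2,4,6-tris(methoxymethoxy)phenyl][2,4,5-tris(allyloxy)phenyl]methanol (racemic), via aryllithium 5 (not isolated)
Conditions: n-BuLi, THF, 0 °C; then 2, −78 °C → rt; H2O
Reagents that add atoms: none
Why: Directed ortho-metalation between two MOM ethers followed by 1,2-addition of the aryllithium to the aldehyde; the new carbinol centre is racemic and is erased in step 4.

Step 4
Reactants: 6 [2,4,6-tris(methoxymethoxy)phenyl][2,4,5-tris(allyloxy)phenyl]methanol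
Product: 7 [2,4,6-tris(methoxymethoxy)phenyl][2,4,5-tris(allyloxy)phenyl]methanone
Conditions: MnO2 (activated, excess), CH2Cl2, rt
Reagents that add atoms: none
Why: MnO2 oxidation of a doubly benzylic, electron-rich secondary alcohol to the diaryl ketone; acetals and allyl ethers are inert.

Step 5
Reactants: 7 [2,4,6-tris(methoxymethoxy)phenyl][2,4,5-tris(allyloxy)phenyl]methanone
Product: 8 (2,4,6-trihydroxyphenyl)[2,4,5-tris(allyloxy)phenyl]methanone
Conditions: conc. HCl (cat.), MeOH, 50 °C
Reagents that add atoms: none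
Why: Acid-catalysed transacetalisation (MOM cleavage) in methanol frees the acylphloroglucinol, while aryl allyl ethers are stable to dilute acid.

Step 6
Reactants: 8 (2,4,6-trihydroxyphenyl)[2,4,5-tris(allyloxy)phenyl]methanone; 9 prenyl bromide
Product: 10 [2,4,6-trihydroxy-3,5-bis(3-methylbut-2-en-1-yl)phenyl][2,4,5-tris(allyloxy)phenyl]methanone
Conditions: 9 (2.1 equiv), 10% aq. KOH, 0 °C → rt
Reagents that add atoms: none
Why: Twofold C-alkylation of the acylphloroglucinol polyanion in water (Friedel–Crafts-type C-prenylation), where solvation of the phenolate oxygens steers the allylic bromide to the two free ring carbons.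

Step 7
Reactants: 11 propargyl alcohol; 12 5-bromo-2-methylpent-2-ene
Product: 13 7-methyloct-6-en-2-yn-1-ol
Conditions: n-BuLi (2.1 equiv), THF/DMPU, −78 → 0 °C; then 12, rt; H2O
Reagents that add atoms: none
Why: SN2 alkylation of dilithiated propargyl alcohol at the acetylide carbon by the primary bromide.

Step 8
Reactants: 13 7-methyloct-6-en-2-yn-1-ol
Product: 15 (2E)-2-(hydroxymethyl)-3,7-dimethylocta-2,6-dienal, via alkenylmagnesium bromide 14 (not isolated)
Conditions: MeMgBr (4 equiv), Fe(acac)3 (10 mol %), THF, −78 → 0 °C; then DMF, 0 °C; H2O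
Reagents that add atoms: methylmagnesium bromide, C[Mg]Br; N,N-dimethylformamide, CN(C)C=O
Why: Alkoxide-directed iron-catalysed syn-carbomagnesiation puts methyl on the distal alkyne carbon and magnesium on the proximal one (methyl and Mg cis in 14), and formylation of the alkenyl Grignard with DMF (Bouveault reaction) keeps the geometry, so CHO is cis to methyl and CH2OH cis to the homoprenyl chain.

Step 9
Reactants: 10 [2,4,6-trihydroxy-3,5-bis(3-methylbut-2-en-1-yl)phenyl][2,4,5-tris(allyloxy)phenyl]methanone; 15 (2E)-2-(hydroxymethyl)-3,7-dimethylocta-2,6-dienal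
Product: 16 (2E)-2-{[4-(2,4,5-tris(allyloxy)benzoyl)-3,5-dihydroxy-2,6-bis(3-methylbut-2-en-1-yl)phenoxy]methyl}-3,7-dimethylocta-2,6-dienal
Conditions: PPh3, DIAD, THF, 0 °C → rt
Reagents that add atoms: none
Why: Mitsunobu etherification: SN2 displacement at the primary allylic carbon (the fully substituted γ-carbon rules out allylic transposition) by the most acidic phenol, the 4-OH that is not hydrogen-bonded to the ketone; the alkene geometry is untouched.

Step 10
Reactants: 16 (2E)-2-{[4-(2,4,5-tris(allyloxy)benzoyl)-3,5-dihydroxy-2,6-bis(3-methylbut-2-en-1-yl)phenoxy]methyl}-3,7-dimethylocta-2,6-dienal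
Product: 18 (1S,5S,7R,8S)-3-[2,4,5-tris(allyloxy)benzoyl]-4-hydroxy-8-methyl-8-(4-methylpent-3-en-1-yl)-1,5-bis(3-methylbut-2-en-1-yl)-2,9-dioxobicyclo[3.3.1]non-3-ene-7-carbaldehyde (formyl equatorial; C8 methyl axial), via cyclohexadienone 17 (not isolated)
Conditions: 2,7-bis[(cinchonidinium-1-yl)methyl]naphthalene dibromide (20 mol %), CsOH·H2O (3 equiv), 4 Å MS, CH2Cl2, −40 °C → rt; then 1 M HCl
Reagents that add atoms: none
Why: Proposed new method: deprotonation of a chelated phenol of 16 should turn the ortho-Claisen rearrangement into a charge-accelerated [3,3] shift (in the polar limit an intramolecular conjugate addition of the prenylated ortho carbon to C8 of the enal, with the ring oxygen leaving as the C9 carbonyl), and tight pairing of the phenolate with the chiral bis-ammonium cation is expected to select one of the two enantiotopic faces of a prenylated ortho carbon; the closest known reaction types are the thermal ortho-Claisen rearrangement of ortho-blocked aryl allyl ethers to cyclohexadienones and the cinchona-ammonium-mediated enantioselective alkylative dearomatisation–annulation of prenylated acylphloroglucinols with 2-(acyloxymethyl)enals. The shift gives 17 with the C1–C8 bond and a newly exposed 2-methylene aldehyde, and the enolate carbon C5 then adds to C6 in a 6-endo-trig Michael closure of ring B (C5–C6–C7–C8–C1–C9). C8 is tied to C1 by the chair transition state acting on the (E)-alkene (the methyl cis to CHO ends axial on ring B and anti to C2, the homoprenyl chain equatorial), the absolute sense at C1 comes from the chiral cation, C5 follows because C6 can only reach the ring face that carries the side chain, and C7 ends as the equatorial aldehyde after base equilibration of the epimerisable formyl centre. The step needs chair over boat and closure at the prenyl-bearing C5 instead of the aroyl-bearing C3: the first rests on the usual chair preference of the sigmatropic shift, the second on C3 being a hindered, weakly nucleophilic tricarbonyl-methide carbon.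

Step 11
Reactants: 18 bicyclic aldehyde (formyl equatorial)
Product: 19 (1S,5S,7R,8S)-4-(allyloxy)-3-[2,4,5-tris(allyloxy)benzoyl]-8-methyl-8-(4-methylpent-3-en-1-yl)-1,5-bis(3-methylbut-2-en-1-yl)-2,9-dioxobicyclo[3.3.1]non-3-ene-7-carbaldehyde
Conditions: K2CO3, DMF, 40 °C; then allyl bromide, rt
Reagents that add atoms: allyl bromide, C=CCBr
Why: The potassium enolate conditions first equilibrate the epimerisable C7 formyl centre to the equatorial position and then O-alkylate the vinylogous acid (Williamson-type; C3 is fully substituted and the C4 oxygen is the less hindered one), which switches off enolate aldol chemistry for steps 12 and 13.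

Step 12
Reactants: 19 allyl enol ether aldehyde
Product: 21 (1S,5S,7S,8S)-4-(allyloxy)-3-[2,4,5-tris(allyloxy)benzoyl]-8-methyl-8-(4-methylpent-3-en-1-yl)-1,5-bis(3-methylbut-2-en-1-yl)-7-(2-oxoethyl)bicyclo[3.3.1]non-3-ene-2,9-dione, via enol ether 20 (not isolated)
Conditions: (methoxymethyl)triphenylphosphonium chloride, KOt-Bu, THF, 0 °C; then 1 M aq. HCl, THF, 0 °C → rt
Reagents that add atoms: (methoxymethyl)triphenylphosphonium chloride, COC[P+](c1ccccc1)(c1ccccc1)c1ccccc1.[Cl-]; water, O
Why: Wittig reaction of the aldehyde, the only unhindered carbonyl group, with the methoxymethylene ylide and mild hydrolysis of enol ether 20 give the one-carbon homologue; the C7 centre was set before and can no longer epimerise afterwards.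

Step 13
Reactants: 21 homologated aldehyde
Product: 22 (1S,5S,7R,8S)-4-(allyloxy)-3-[2,4,5-tris(allyloxy)benzoyl]-8-methyl-8-(4-methylpent-3-en-1-yl)-1,5,7-tris(3-methylbut-2-en-1-yl)bicyclo[3.3.1]non-3-ene-2,9-dione
Conditions: isopropyltriphenylphosphonium iodide, n-BuLi, THF, −78 °C → rt
Reagents that add atoms: isopropyltriphenylphosphonium iodide, CC(C)[P+](c1ccccc1)(c1ccccc1)c1ccccc1.[I-]
Why: Wittig olefination of the aldehyde with the isopropylidene ylide completes the C7 prenyl group; no stereocentre is formed.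

Step 14
Reactants: 22 tetra-O-allyl derivative of the target
Product: 23 target
Conditions: Pd(PPh3)4 (10 mol %), morpholine (20 equiv), THF, rt, Ar
Reagents that add atoms: none
Why: Tsuji–Trost-type deallylation: zerovalent palladium ionises the three aryl allyl ethers and the allyl enol ether and morpholine captures the π-allyl units; the neutral conditions spare the four trisubstituted alkenes and the enolised trione.

**Compound list**

1 | 2,4,5-trihydroxybenzaldehyde | O=Cc1cc(O)c(O)cc1O | starting material
2 | 2,4,5-tris(allyloxy)benzaldehyde | O=Cc1cc(OCC=C)c(OCC=C)cc1OCC=C | intermediate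
3 | phloroglucinol (benzene-1,3,5-triol) | Oc1cc(O)cc(O)c1 | starting material
4 | 1,3,5-tris(methoxymethoxy)benzene | COCOc1cc(OCOC)cc(OCOC)c1 | intermediate
5 | [2,4,6-tris(methoxymethoxy)phenyl]lithium | [Li]c1c(OCOC)cc(OCOC)cc1OCOC | intermediate
6 | [2,4,6-tris(methoxymethoxy)phenyl][2,4,5-tris(allyloxy)phenyl]methanol (racemic) | COCOc1cc(OCOC)c(C(O)c2cc(OCC=C)c(OCC=C)cc2OCC=C)c(OCOC)c1 | intermediate
7 | [2,4,6-tris(methoxymethoxy)phenyl][2,4,5-tris(allyloxy)phenyl]methanone | COCOc1cc(OCOC)c(C(=O)c2cc(OCC=C)c(OCC=C)cc2OCC=C)c(OCOC)c1 | intermediate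
8 | (2,4,6-trihydroxyphenyl)[2,4,5-tris(allyloxy)phenyl]methanone | Oc1cc(O)c(C(=O)c2cc(OCC=C)c(OCC=C)cc2OCC=C)c(O)c1 | intermediate
9 | prenyl bromide (1-bromo-3-methylbut-2-ene) | CC(C)=CCBr | starting material
10 | [2,4,6-trihydroxy-3,5-bis(3-methylbut-2-en-1-yl)phenyl][2,4,5-tris(allyloxy)phenyl]methanone | CC(C)=CCc1c(O)c(CC=C(C)C)c(O)c(C(=O)c2cc(OCC=C)c(OCC=C)cc2OCC=C)c1O | intermediate
11 | propargyl alcohol (prop-2-yn-1-ol) | C#CCO | starting material
12 | 5-bromo-2-methylpent-2-ene | CC(C)=CCCBr | starting material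
13 | 7-methyloct-6-en-2-yn-1-ol | CC(C)=CCCC#CCO | intermediate
14 | bromomagnesium (2E)-2-(bromomagnesio)-3,7-dimethylocta-2,6-dien-1-olate (Mg cis to the C3 methyl) | Br[Mg]OC/C([Mg]Br)=C(/C)CCC=C(C)C | intermediate
15 | (2E)-2-(hydroxymethyl)-3,7-dimethylocta-2,6-dienal (CHO cis to the C3 methyl, CH2OH cis to the chain) | OC/C(C=O)=C(/C)CCC=C(C)C | intermediate
16 | (2E)-2-{[4-(2,4,5-tris(allyloxy)benzoyl)-3,5-dihydroxy-2,6-bis(3-methylbut-2-en-1-yl)phenoxy]methyl}-3,7-dimethylocta-2,6-dienal | O=C/C(COc1c(CC=C(C)C)c(O)c(C(=O)c2cc(OCC=C)c(OCC=C)cc2OCC=C)c(O)c1CC=C(C)C)=C(\C)CCC=C(C)C | intermediate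
17 | (6R)-4-[2,4,5-tris(allyloxy)benzoyl]-6-[(3S)-2-formyl-3,7-dimethylocta-1,6-dien-3-yl]-3,5-dihydroxy-2,6-bis(3-methylbut-2-en-1-yl)cyclohexa-2,4-dien-1-one | CC(C)=CCC[C@@](C)(C(C=O)=C)[C@@]1(CC=C(C)C)C(=O)C(CC=C(C)C)=C(O)C(C(=O)c2cc(OCC=C)c(OCC=C)cc2OCC=C)=C1O | intermediate
18 | (1S,5S,7R,8S)-3-[2,4,5-tris(allyloxy)benzoyl]-4-hydroxy-8-methyl-8-(4-methylpent-3-en-1-yl)-1,5-bis(3-methylbut-2-en-1-yl)-2,9-dioxobicyclo[3.3.1]non-3-ene-7-carbaldehyde (formyl equatorial, C8 methyl axial) | CC(C)=CCC[C@@]1(C)[C@H](C=O)C[C@]2(CC=C(C)C)C(=O)[C@@]1(CC=C(C)C)C(=O)C(C(=O)c1cc(OCC=C)c(OCC=C)cc1OCC=C)=C2O | intermediate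
19 | (1S,5S,7R,8S)-4-(allyloxy)-3-[2,4,5-tris(allyloxy)benzoyl]-8-methyl-8-(4-methylpent-3-en-1-yl)-1,5-bis(3-methylbut-2-en-1-yl)-2,9-dioxobicyclo[3.3.1]non-3-ene-7-carbaldehyde | CC(C)=CCC[C@@]1(C)[C@H](C=O)C[C@]2(CC=C(C)C)C(=O)[C@@]1(CC=C(C)C)C(=O)C(C(=O)c1cc(OCC=C)c(OCC=C)cc1OCC=C)=C2OCC=C | intermediate
20 | (1S,5S,7S,8S)-4-(allyloxy)-3-[2,4,5-tris(allyloxy)benzoyl]-7-(2-methoxyethenyl)-8-methyl-8-(4-methylpent-3-en-1-yl)-1,5-bis(3-methylbut-2-en-1-yl)bicyclo[3.3.1]non-3-ene-2,9-dione (E/Z mixture at the enol ether) | CC(C)=CCC[C@@]1(C)[C@H](C=COC)C[C@]2(CC=C(C)C)C(=O)[C@@]1(CC=C(C)C)C(=O)C(C(=O)c1cc(OCC=C)c(OCC=C)cc1OCC=C)=C2OCC=C | intermediate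
21 | (1S,5S,7S,8S)-4-(allyloxy)-3-[2,4,5-tris(allyloxy)benzoyl]-8-methyl-8-(4-methylpent-3-en-1-yl)-1,5-bis(3-methylbut-2-en-1-yl)-7-(2-oxoethyl)bicyclo[3.3.1]non-3-ene-2,9-dione | CC(C)=CCC[C@@]1(C)[C@H](CC=O)C[C@]2(CC=C(C)C)C(=O)[C@@]1(CC=C(C)C)C(=O)C(C(=O)c1cc(OCC=C)c(OCC=C)cc1OCC=C)=C2OCC=C | intermediate
22 | (1S,5S,7R,8S)-4-(allyloxy)-3-[2,4,5-tris(allyloxy)benzoyl]-8-methyl-8-(4-methylpent-3-en-1-yl)-1,5,7-tris(3-methylbut-2-en-1-yl)bicyclo[3.3.1]non-3-ene-2,9-dione | CC(C)=CCC[C@@]1(C)[C@H](CC=C(C)C)C[C@]2(CC=C(C)C)C(=O)[C@@]1(CC=C(C)C)C(=O)C(C(=O)c1cc(OCC=C)c(OCC=C)cc1OCC=C)=C2OCC=C | intermediate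
23 | (1S,5S,7R,8S)-4-hydroxy-8-methyl-8-(4-methylpent-3-en-1-yl)-1,5,7-tris(3-methylbut-2-en-1-yl)-3-(2,4,5-trihydroxybenzoyl)bicyclo[3.3.1]non-3-ene-2,9-dione (C7 prenyl equatorial, C8 methyl axial) | CC(C)=CCC[C@@]1(C)[C@H](CC=C(C)C)C[C@]2(CC=C(C)C)C(=O)[C@@]1(CC=C(C)C)C(=O)C(C(=O)c1cc(O)c(O)cc1O)=C2O | target

**Step count and risks**

Total step count: 14. Longest linear sequence: 11 steps (3 → 4 → 6 → 7 → 8 → 10 → 16 → 18 → 19 → 21 → 22 → 23).

Steps most likely to fail:

Step 10 (proposed new method). The ion pair may discriminate poorly between the two enantiotopic faces of an ortho carbon, with an uncatalysed shift competing. Some material may also leak through the boat transition state, and the axial aldehyde may be held back by reversible aldol addition of C3. Fallback with known chemistry only, setting out from 16: heat 16 with K2CO3 in toluene (80 °C), an uncatalysed ortho-Claisen rearrangement followed by base-mediated Michael closure. This should give 18 as the racemate, that is 18 together with the mirror-image bicyclic aldehyde F2, formed through the mirror-image cyclohexadienone F1. The enantiomers are separated by preparative chromatography on a cellulose tris(3,5-dimethylphenylcarbamate) phase, and the route resumes at 18.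

Step 9. Activation may be sluggish at a phenol flanked by two prenyl groups, the ambident phenol may be alkylated at carbon or at a chelated hydroxyl, and the alkene geometry may be lost by reversible phosphine addition to the enal. Fallback, setting out from 10 and 15: give up the tether. Acetylation of 15 (Ac2O, pyridine) gives the allylic acetate (2E)-2-(acetoxymethyl)-3,7-dimethylocta-2,6-dienal F3. F3 and 10 are combined under the chiral ammonium/CsOH·H2O conditions of step 10 in an intermolecular alkylative dearomatisation–annulation (Michael addition, acetate elimination, Michael addition through 17), which comes back to the route at 18. The price is that C8 is then set in an open transition state, so its configuration relative to C1 would have to be proven at 18.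

Step 8. The carbomagnesiation may be incomplete or not regioselective, the alkenylmetal may lose its geometry, formylation next to the alkoxide may be poor, and the hydroxymethyl enal may isomerise on handling. Fallback by stereospecific carbocupration, setting out from 12: magnesium in THF gives the Grignard reagent (4-methylpent-3-en-1-yl)magnesium bromide F4. With CuBr·SMe2 it adds syn to methyl but-2-ynoate at −78 °C to give the alkenylcopper methyl (2Z)-2-cuprio-3,7-dimethylocta-2,6-dienoate F5. Iodine converts this into the iodo ester methyl (2Z)-2-iodo-3,7-dimethylocta-2,6-dienoate F6 (iodine cis to the homoprenyl chain). i-Bu2AlH reduction gives the iodo alcohol (2Z)-2-iodo-3,7-dimethylocta-2,6-dien-1-ol F7, and MnO2 oxidation the iodo enal (2Z)-2-iodo-3,7-dimethylocta-2,6-dienal F8. Stille coupling of F8 with (tributylstannyl)methanol (Pd(PPh3)4, dioxane, 80 °C) puts the hydroxymethyl group where iodine was and comes back to the route at 15.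

**Further compounds**

F1 | step 10 | mirror-image cyclohexadienone, (6S)-4-[2,4,5-tris(allyloxy)benzoyl]-6-[(3R)-2-formyl-3,7-dimethylocta-1,6-dien-3-yl]-3,5-dihydroxy-2,6-bis(3-methylbut-2-en-1-yl)cyclohexa-2,4-dien-1-one | CC(C)=CCC[C@](C)(C(C=O)=C)[C@]1(CC=C(C)C)C(=O)C(CC=C(C)C)=C(O)C(C(=O)c2cc(OCC=C)c(OCC=C)cc2OCC=C)=C1O
F2 | step 10 | mirror-image bicyclic aldehyde, (1R,5R,7S,8R)-enantiomer of 18 | CC(C)=CCC[C@]1(C)[C@@H](C=O)C[C@@]2(CC=C(C)C)C(=O)[C@]1(CC=C(C)C)C(=O)C(C(=O)c1cc(OCC=C)c(OCC=C)cc1OCC=C)=C2O
F3 | step 9 | (2E)-2-(acetoxymethyl)-3,7-dimethylocta-2,6-dienal | CC(=O)OC/C(C=O)=C(/C)CCC=C(C)C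
F4 | step 8 | (4-methylpent-3-en-1-yl)magnesium bromide | CC(C)=CCC[Mg]Br
F5 | step 8 | methyl (2Z)-2-cuprio-3,7-dimethylocta-2,6-dienoate (copper cis to the homoprenyl chain) | COC(=O)/C([Cu])=C(\C)CCC=C(C)C
F6 | step 8 | methyl (2Z)-2-iodo-3,7-dimethylocta-2,6-dienoate | COC(=O)/C(I)=C(\C)CCC=C(C)C
F7 | step 8 | (2Z)-2-iodo-3,7-dimethylocta-2,6-dien-1-ol | OC/C(I)=C(\C)CCC=C(C)C
F8 | step 8 | (2Z)-2-iodo-3,7-dimethylocta-2,6-dienal | O=C/C(I)=C(\C)CCC=C(C)C
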